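**Assumption:** the target C22H28O6 has no stereocentre and is achiral, so no enantiomer has to be selected. The only stereo-element in the route is the E-alkene of 5, which is removed in step 2.

**Retrosynthetic overview**
- Target ester ⇒ (acyl C–O, esterification) 3-(3,4-dimethoxyphenyl)propanoic acid + 3-(3,4-dimethoxyphenyl)propan-1-ol.
- The alcohol ⇒ (FGI, reduction) the same propanoic acid, so one C6–C3 building block supplies both halves.
- The propanoic acid ⇒ (FGI, hydrogenation) (E)-3,4-dimethoxycinnamic acid.
- The cinnamic acid ⇒ (Cα–Cβ bond, aldol-type Knoevenagel–Doebner condensation) veratraldehyde + malonic acid.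
- No ring is formed. Both arene rings are bought with veratraldehyde.

**Route**

Step 1
Reactants: 1 3,4-dimethoxybenzaldehyde (veratraldehyde); 2 malonic acid
Product: 5 (E)-3-(3,4-dimethoxyphenyl)prop-2-enoic acid, via aldol adduct 3 (not isolated), via benzylidenemalonic acid 4 (not isolated)
Conditions: 2 (1.5 equiv), piperidine (0.1 equiv), pyridine, 90 → 115 °C, 4 h; then cold aq HCl, filter, recrystallise (EtOH)
Reagents that add atoms: none
Why: In this Knoevenagel–Doebner condensation (an intermolecular aldol-type condensation) the malonic acid enolate adds to the non-enolisable aldehyde, and dehydration plus pyridine-promoted decarboxylation drive the reaction irreversibly to the thermodynamic E-acid; no stereocentre remains.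

Step 2
Reactants: 5 (E)-3-(3,4-dimethoxyphenyl)prop-2-enoic acid
Product: 6 3-(3,4-dimethoxyphenyl)propanoic acid
Conditions: H2 (1 atm), 10% Pd/C, EtOH–THF, rt
Reagents that add atoms: none
Why: Catalytic heterogeneous hydrogenation saturates the conjugated C=C at 1 atm, while the arene, the aryl methyl ethers and the CO2H group are inert and no benzylic C–O bond is present to be cleaved; no stereocentre is created.

Step 3 (about half of 6 is used here; the rest is kept for step 4)
Reactants: 6 3-(3,4-dimethoxyphenyl)propanoic acid
Product: 8 3-(3,4-dimethoxyphenyl)propan-1-ol, via trialkoxyboroxine 7 (not isolated)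
Conditions: BH3·THF (1.3 equiv), THF, 0 °C → rt; then H2O
Reagents that add atoms: none
Why: In this borane reduction of a carboxylic acid the electrophilic hydride reacts fast through the acyloxyborane down to the alkoxyboroxine, which water hydrolyses to the primary alcohol, and the aryl ethers do not react; no stereocentre is created.

Step 4
Reactants: 6 3-(3,4-dimethoxyphenyl)propanoic acid; 8 3-(3,4-dimethoxyphenyl)propan-1-ol
Product: 10 3-(3,4-dimethoxyphenyl)propyl 3-(3,4-dimethoxyphenyl)propanoate, via O-acylisourea 9 (not isolated)
Conditions: 6 (1.05 equiv), DCC (1.1 equiv), DMAP (0.1 equiv), CH2Cl2, 0 °C → rt; filter, wash (dil. HCl, aq NaHCO3), SiO2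
Reagents that add atoms: none
Why: In this Steglich esterification DCC activates the unhindered acid and the nucleophilic catalyst DMAP passes the acyl group to the unhindered primary alcohol faster than the O→N acyl shift, under neutral mild conditions that leave all four methyl ethers untouched; no stereocentre is involved.

**Compound list**
1 | 3,4-dimethoxybenzaldehyde (veratraldehyde) | COc1ccc(C=O)cc1OC | starting material
2 | malonic acid | OC(=O)CC(=O)O | starting material
3 | 2-[(3,4-dimethoxyphenyl)(hydroxy)methyl]propanedioic acid (racemic, transient aldol adduct) | COc1ccc(C(O)C(C(=O)O)C(=O)O)cc1OC | intermediate (not isolated)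
4 | 2-(3,4-dimethoxybenzylidene)propanedioic acid | COc1ccc(C=C(C(=O)O)C(=O)O)cc1OC | intermediate (not isolated)
5 | (E)-3-(3,4-dimethoxyphenyl)prop-2-enoic acid | COc1ccc(/C=C/C(=O)O)cc1OC | intermediate
6 | 3-(3,4-dimethoxyphenyl)propanoic acid | COc1ccc(CCC(=O)O)cc1OC | intermediate
7 | 2,4,6-tris[3-(3,4-dimethoxyphenyl)propoxy]boroxine | COc1ccc(CCCOB2OB(OCCCc3ccc(OC)c(OC)c3)OB(OCCCc3ccc(OC)c(OC)c3)O2)cc1OC | intermediate (not isolated)
8 | 3-(3,4-dimethoxyphenyl)propan-1-ol | COc1ccc(CCCO)cc1OC | intermediate
9 | N,N'-dicyclohexyl-O-[3-(3,4-dimethoxyphenyl)propanoyl]isourea | COc1ccc(CCC(=O)OC(=NC2CCCCC2)NC2CCCCC2)cc1OC | intermediate (not isolated)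
10 | 3-(3,4-dimethoxyphenyl)propyl 3-(3,4-dimethoxyphenyl)propanoate (achiral) | COc1ccc(CCCOC(=O)CCc2ccc(OC)c(OC)c2)cc1OC | target

**Total step count:** 4
**Longest linear sequence:** 4 (1 → 5 → 6 → 8 → 10; 6 enters a second time in step 4)

**Steps most likely to fail, with fallbacks**

Step 4 (risks: O→N acyl shift to the N-acylurea, and urea that is hard to remove). The fallback forms the ester C–O bond by O-alkylation instead of acyl transfer. It sets out from 8 and comes back to the route at 10. Alcohol 8 is treated with MsCl and Et3N in CH2Cl2 at 0 °C to give 3-(3,4-dimethoxyphenyl)propyl methanesulfonate F4. This mesylate is then displaced in an SN2 reaction by the caesium carboxylate of 6 (Cs2CO3, DMF, 50 °C) to give 10.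

Step 3 (risks: aged borane solution, incomplete reduction, slow hydrolysis of the boron esters). The fallback changes both the substrate class and the type of hydride. It sets out from 6 and comes back at 8. Fischer esterification of 6 (MeOH, cat. H2SO4, reflux) gives methyl 3-(3,4-dimethoxyphenyl)propanoate F3. This ester is reduced with the nucleophilic hydride LiAlH4 (THF, 0 °C, Fieser work-up) to give 8.

Step 1 (risks: incomplete decarboxylation, or stalled condensation of the electron-rich aldehyde). The fallback uses a more acidic C–H partner and bypasses the cinnamic acid and its hydrogenation. It sets out from 1 and comes back at 6.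
- Knoevenagel condensation of 1 with Meldrum's acid (cat. piperidine/AcOH, EtOH, rt) precipitates 5-(3,4-dimethoxybenzylidene)-2,2-dimethyl-1,3-dioxane-4,6-dione F1.
- Conjugate reduction with NaBH4 (CH2Cl2–AcOH, 0 °C) gives 5-(3,4-dimethoxybenzyl)-2,2-dimethyl-1,3-dioxane-4,6-dione F2.
- Heating F2 in pyridine–water (10:1, reflux) opens the ring and decarboxylates it to 6.

**Further compounds**
F1 | step 1 | 5-(3,4-dimethoxybenzylidene)-2,2-dimethyl-1,3-dioxane-4,6-dione | COc1ccc(C=C2C(=O)OC(C)(C)OC2=O)cc1OC
F2 | step 1 | 5-(3,4-dimethoxybenzyl)-2,2-dimethyl-1,3-dioxane-4,6-dione | COc1ccc(CC2C(=O)OC(C)(C)OC2=O)cc1OC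
F3 | step 3 | methyl 3-(3,4-dimethoxyphenyl)propanoate | COC(=O)CCc1ccc(OC)c(OC)c1
F4 | step 4 | 3-(3,4-dimethoxyphenyl)propyl methanesulfonate | COc1ccc(CCCOS(C)(=O)=O)cc1OC
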